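The plan rests on cutting the C2'–C3' bond of quinone ring A. Both ends of that bond are enolisable positions. C2' carries the ethyl group next to C1'=O, C3' carries the ether oxygen next to C4'=O, and the two carbonyls hang on the neighbouring ring-fusion carbons C8a' and C4a'. Two donor carbons can be united only by oxidation. In one operation the key step makes this bond, closes ring A, aromatises it and oxidises it to the quinone. Precursor 24 is the ortho-diacylarene in latent form: C1' is a TIPS enol ether, and the C4' ketone bears a CH2–O link to quaternary C2 of fragment B, whose future C3/C4 diketone is stored as a cis-diol acetonide.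

Key step: step 14

Conventions, design choices and one assumption
- Primed locants refer to the quinone half (1,4-naphthoquinone numbering). Unprimed locants refer to fragment B (1-tetralone numbering: C1 ketone next to C8a, C2 quaternary).
- A free ortho-diketone would place an enolate beside a ketone as soon as base arrives. Five-membered aldol closure is intramolecular, whereas the second deprotonation is not. C1' therefore enters as an enol silane, which serves as both protecting group and C2' donor.
- A C4 ketone next to C3H2 would set the ether oxygen beta to an enolisable carbonyl. Once ring A is a quinone, that oxygen is a vinylogous carboxylate, so half the molecule would be expelled. C3 and C4 are therefore oxygenated together early and oxidised together late.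
- The tertiary ether is made by alkylation with a small activated bromide. An aryl diazoketone flanked by a methoxy and an acyl group would be consumed by intramolecular ylide formation before it met a hindered tertiary alcohol.
- Compounds 3–8 are racemic. C4 in 9–12 is a mixture of epimers that step 7 erases.
- The same spatial arrangement at C2 is R in 9–29 and S in 30 and 31, because C3 outranks C1 once it is a carbonyl.
- Assumption: the (+)-oxaziridine attacks the enolate face that gives 2R, as expected for 2-alkyl-8-methoxy-1-tetralone enolates. Otherwise its antipode would be used.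

Step 1
Reactants: 1 1,2,4-trimethoxybenzene; 2 2-bromobutanoyl bromide (racemic)
Product: 3 2-bromo-1-(2,4,5-trimethoxyphenyl)butan-1-one (racemic)
Conditions: SnCl4, CH2Cl2, 0 °C
Reagents that add atoms: none
Why: Friedel–Crafts acylation takes place at C5 of 1, para to one methoxy group and ortho to another, and a mild Lewis acid at low temperature spares the methyl ethers and the C–Br bond; the bromine-bearing centre is racemic and is erased in step 5.

Step 2
Reactants: 3 2-bromo-1-(2,4,5-trimethoxyphenyl)butan-1-one
Product: 4 O-ethyl S-[1-oxo-1-(2,4,5-trimethoxyphenyl)butan-2-yl] dithiocarbonate (racemic)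
Conditions: EtOC(S)SK, acetone, 0 °C
Reagents that add atoms: potassium O-ethyl dithiocarbonate, CCOC(=S)[S-].[K+]
Why: SN2 displacement of the activated alpha-bromo ketone by the soft xanthate sulfur is the standard entry to such radical precursors.

Step 3
Reactants: 4 xanthate; 5 vinyl pivalate
Product: 6 1-[(ethoxycarbonothioyl)sulfanyl]-3-ethyl-4-oxo-4-(2,4,5-trimethoxyphenyl)butyl pivalate (diastereomer mixture, racemic)
Conditions: dilauroyl peroxide (cat., in portions), EtOAc, reflux
Reagents that add atoms: none
Why: Xanthate-transfer radical addition: the electrophilic alpha-keto radical adds to the CH2 terminus of the electron-rich vinyl ester and the adduct radical is capped by xanthate transfer, which forms C2–C3 and places oxygen on the future C4 without any need for stereocontrol.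

Step 4
Reactants: 6 xanthate adduct
Product: 7 2-ethyl-5,6,8-trimethoxy-4-(pivaloyloxy)-3,4-dihydronaphthalen-1(2H)-one (cis/trans mixture, racemic)
Conditions: dilauroyl peroxide (1.2 equiv, in portions), EtOAc, reflux
Reagents that add atoms: none
Why: Peroxide-mediated radical cyclisation of a xanthate onto an arene, the established xanthate route to alpha-tetralones, closes C4–C4a at the only free position ortho to the ketone (a site that ionic alkylation or acylation would not reach), and the peroxide re-aromatises the cyclohexadienyl radical.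

Step 5
Reactants: 7 4-pivaloyloxy tetralone
Product: 9 (2R)-2-ethyl-2-hydroxy-5,6,8-trimethoxy-4-(pivaloyloxy)-3,4-dihydronaphthalen-1(2H)-one (both C4 epimers), via sodium enolate 8 (not isolated)
Conditions: NaN(SiMe3)2 (1.05 equiv), THF, −78 °C, short enolisation; (+)-[(8,8-dimethoxycamphoryl)sulfonyl]oxaziridine, −78 °C; aq. NH4Cl
Reagents that add atoms: (+)-[(8,8-dimethoxycamphoryl)sulfonyl]oxaziridine, CC1([C@@H]2CC[C@]13CS(=O)(=O)N4[C@@]3(C2(OC)OC)O4)C
Why: Davis asymmetric enolate hydroxylation: all stereoisomers of 7 lose C2 in the planar enolate, and the camphor-derived oxaziridine, the reagent suited to 2-alkyl-8-methoxy-1-tetralone enolates, transfers oxygen under reagent control to the face that makes C2 R.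

Step 6
Reactants: 9 (2R)-carbinol; 10 2-bromo-N-methoxy-N-methylacetamide
Product: 12 2-{[(2R)-2-ethyl-5,6,8-trimethoxy-1-oxo-4-(pivaloyloxy)-1,2,3,4-tetrahydronaphthalen-2-yl]oxy}-N-methoxy-N-methylacetamide (both C4 epimers), via sodium alkoxide 11 (not isolated)
Conditions: NaH, Bu4NI (cat.), THF–DMF, 0 °C to rt
Reagents that add atoms: none
Why: Williamson ether synthesis builds the crowded tertiary ether on a small, carbonyl-activated primary bromide; the ketone cannot enolise and the bulky pivalate resists attack or 1,3-acyl shift by the alkoxide.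

Step 7
Reactants: 12 Weinreb amide ether
Product: 13 2-{[(2R)-2-ethyl-5,6,8-trimethoxy-1-oxo-1,2-dihydronaphthalen-2-yl]oxy}-N-methoxy-N-methylacetamide
Conditions: TsOH (cat.), toluene, 90 °C
Reagents that add atoms: none
Why: Acid-catalysed E1 loss of pivalic acid from benzylic C4 (cation supported by the ortho 5-methoxy group) normally aromatises such tetralones, but with C2 quaternary it must stop at the C3=C4 alkene, and it merges both C4 epimers into one compound.

Step 8
Reactants: 13 C3=C4 alkene
Product: 14 (2R,3S,4S)-3,4-diol, 2-{[2-ethyl-3,4-dihydroxy-5,6,8-trimethoxy-1-oxo-1,2,3,4-tetrahydronaphthalen-2-yl]oxy}-N-methoxy-N-methylacetamide (cis-diol, trans to the C2 oxygen)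
Conditions: OsO4 (cat.), N-methylmorpholine N-oxide, acetone–H2O, rt
Reagents that add atoms: osmium tetroxide (catalytic oxygen carrier), O=[Os](=O)(=O)=O; N-methylmorpholine N-oxide, C[N+]1([O-])CCOCC1; water, O
Why: Upjohn cis-dihydroxylation of the styrene-type alkene should occur anti to the pseudo-axial allylic C2 alkoxy group to give the 3S,4S diol, and since both new centres are temporary an imperfect facial selectivity costs nothing in the end.

Step 9
Reactants: 14 cis-diol
Product: 15 (2R,3S,4S)-3,4-O-isopropylidene derivative of 14 (Weinreb amide acetonide)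
Conditions: Me2C(OMe)2, PPTS (cat.), CH2Cl2, rt
Reagents that add atoms: 2,2-dimethoxypropane, COC(C)(C)OC
Why: Acid-catalysed transketalisation locks the cis-diol as an acetonide that is inert to organolithiums, amide bases and copper salts.

Step 10
Reactants: 16 2,4,5-trimethoxybenzoic acid
Product: 18 2-bromo-3,4,6-trimethoxybenzoic acid, via dilithiated benzoate 17 (not isolated)
Conditions: s-BuLi (2.2 equiv), TMEDA, THF, −78 °C; BrCl2CCCl2Br, −78 °C to rt; aq. HCl
Reagents that add atoms: 1,2-dibromo-1,1,2,2-tetrachloroethane, ClC(Cl)(Br)C(Cl)(Cl)Br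
Why: Directed ortho-metalation of the unprotected benzoic acid: C6–H lies between the lithium carboxylate and the 5-methoxy group, both of which steer s-BuLi/TMEDA there, and the aryllithium is brominated by halogen transfer from the polyhaloethane.

Step 11
Reactants: 18 bromo acid; 19 n-propylmagnesium chloride
Product: 21 1-(2-bromo-3,4,6-trimethoxyphenyl)butan-1-one, via acid chloride 20 (not isolated)
Conditions: (COCl)2, DMF (cat.), CH2Cl2, rt; concentrate; 19, Fe(acac)3 (3 mol %), THF, −78 °C
Reagents that add atoms: none
Why: Acid chloride formation followed by iron-catalysed acylation of the Grignard reagent gives the ketone without over-addition, because the doubly ortho-substituted carbonyl is shielded and the aryl bromide is inert at this temperature.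

Step 12
Reactants: 21 bromo ketone
Product: 22 (Z)-[1-(2-bromo-3,4,6-trimethoxyphenyl)but-1-en-1-yl]oxy-triisopropylsilane
Conditions: i-Pr3SiOTf, Et3N, CH2Cl2, 0 °C to rt
Reagents that add atoms: triisopropylsilyl trifluoromethanesulfonate, CC(C)[Si](C(C)C)(C(C)C)OS(=O)(=O)C(F)(F)F
Why: Soft enolisation with a silyl triflate and a tertiary amine gives the (Z)-enol silane (geometry irrelevant), which removes the electrophilic C1' carbonyl for steps 13 and 14 and is at the same time the C2' donor of the key step.

Step 13
Reactants: 22 bromo enol silane; 15 Weinreb amide acetonide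
Product: 24 keto enol silane (latent ortho-diacylarene): the arene of 22 with Br replaced by C(=O)CH2–O–C2 of the fragment B acetonide (2R,3S,4S), via aryllithium 23 (not isolated)
Conditions: t-BuLi (2.0 equiv), Et2O, −78 °C; 15 in THF, −78 to −40 °C; aq. NH4Cl
Reagents that add atoms: none
Why: Bromine–lithium exchange and Weinreb ketone synthesis: the chelated tetrahedral adduct stops at the ketone stage, the amide carbonyl on a CH2 group is far more accessible than the neopentyl-type C1 ketone of fragment B, and the bulky TIPS group suppresses 1,4 O-to-C silyl migration in 23.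

Step 14
Reactants: 24 keto enol silane
Product: 28 2'-ethyl-5',6',8'-trimethoxy-1',4'-naphthoquinon-3'-yl ether of the fragment B acetonide (2R,3S,4S), via lithium enolate 25 (not isolated), via 2,3-dihydroquinone 26 (not isolated), via naphthalene-1,4-diol 27 (not isolated)
Conditions: LiN(SiMe3)2 (1.1 equiv), THF, −78 °C; CuCl2 (3 equiv) in DMF, high dilution, −78 to 0 °C; then air, rt
Reagents that add atoms: none
Why: Proposed new method: LiN(SiMe3)2 removes a C3' proton of the only enolisable ketone, divalent copper takes one electron from this alpha-alkoxy enolate, and the C3' radical (or, after a second oxidation, the acyl oxocarbenium ion) is captured at C2' of the neighbouring enol silane, after which loss of the silyl group to chloride gives diketone 26. The closest known reactions are the CuCl2- or FeCl3-mediated intramolecular coupling of ketone bis-enolates to cyclic 1,4-diketones and the oxidative cross-coupling of enol silanes, neither of which has been run on an ortho-diacylarene or carried on to a quinone. The ring closes 6-endo-trig with respect to the C1'=C2' bond, which is also the electronically preferred mode because attack at C2' leaves a benzylic alpha-silyloxy radical. Diketone 26 tautomerises to diol 27, which the copper salts and air oxidise to quinone 28, so C2' and C3' end up sp2, no stereocentre is created and C2, C3 and C4 of fragment B are untouched. The selectivity needed is C–C coupling over five-membered aldol closure, and it is secured because C1' is never a free carbonyl while a C3' enolate exists; fragment B offers only a non-enolisable ketone, an acetonide and no allylic ether.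

Step 15
Reactants: 28 quinone acetonide
Product: 29 quinone ether of the (2R,3S,4S)-3,4-diol
Conditions: CF3CO2H–H2O (9:1), CH2Cl2, 0 °C
Reagents that add atoms: none
Why: Mild aqueous acid hydrolyses the acetonide through its own oxocarbenium ion, under conditions that the hindered vinylogous-ester link and the aryl methyl ethers survive.

Step 16
Reactants: 29 diol
Product: 30 (2S)-hexamethyl ether of the target (fragment B as the 1,3,4-trione)
Conditions: DMSO, (CF3CO)2O, CH2Cl2, −78 °C; Et3N, −78 to −20 °C
Reagents that add atoms: none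
Why: Swern-type oxidation with anhydride-activated DMSO, the standard way from vicinal diols to 1,2-diketones without C–C cleavage, activates both carbinols before base is added, so the ketol stage (the only one from which the quinonyl oxide could be expelled) is passed at low temperature, while C2 bears no hydrogen and keeps its configuration.

Step 17
Reactants: 30 hexamethyl ether
Product: 31 target, (2S)-2-ethyl-2-[(3-ethyl-5,6,8-trihydroxy-1,4-dioxo-1,4-dihydronaphthalen-2-yl)oxy]-5,6,8-trihydroxynaphthalene-1,3,4(2H)-trione
Conditions: BBr3 (excess), CH2Cl2, −78 °C to rt; ice water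
Reagents that add atoms: none
Why: Boron tribromide cleavage of aryl methyl ethers: the four peri ethers are helped by chelation to the neighbouring carbonyls and the C6/C6' ethers by the adjacent borate, whereas the C2–O bond, flanked by two carbonyl groups, can neither ionise nor be attacked from the rear.

Compound list
1 | 1,2,4-trimethoxybenzene | COc1ccc(OC)c(OC)c1 | starting material
2 | 2-bromobutanoyl bromide (racemic) | CCC(Br)C(=O)Br | starting material
3 | 2-bromo-1-(2,4,5-trimethoxyphenyl)butan-1-one (racemic) | CCC(Br)C(=O)c1cc(OC)c(OC)cc1OC | intermediate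
4 | O-ethyl S-[1-oxo-1-(2,4,5-trimethoxyphenyl)butan-2-yl] dithiocarbonate (racemic) | CCOC(=S)SC(CC)C(=O)c1cc(OC)c(OC)cc1OC | intermediate
5 | vinyl pivalate | C=COC(=O)C(C)(C)C | starting material
6 | xanthate adduct, ArC(=O)CH(Et)CH2CH(OPiv)SC(S)OEt (diastereomer mixture) | CCOC(=S)SC(CC(CC)C(=O)c1cc(OC)c(OC)cc1OC)OC(=O)C(C)(C)C | intermediate
7 | 2-ethyl-5,6,8-trimethoxy-4-(pivaloyloxy)-1-tetralone (cis/trans, racemic) | CCC1CC(OC(=O)C(C)(C)C)c2c(OC)c(OC)cc(OC)c2C1=O | intermediate
8 | sodium enolate of 7 | CCC1=C([O-])c2c(OC)cc(OC)c(OC)c2C(OC(=O)C(C)(C)C)C1.[Na+] | intermediate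
9 | (2R)-2-ethyl-2-hydroxy-5,6,8-trimethoxy-4-(pivaloyloxy)-1-tetralone (both C4 epimers) | O[C@]1(CC)CC(OC(=O)C(C)(C)C)c2c(OC)c(OC)cc(OC)c2C1=O | intermediate
10 | 2-bromo-N-methoxy-N-methylacetamide | CON(C)C(=O)CBr | starting material
11 | sodium alkoxide of 9 | [Na+].[O-][C@]1(CC)CC(OC(=O)C(C)(C)C)c2c(OC)c(OC)cc(OC)c2C1=O | intermediate
12 | (2R)-Weinreb amide ether, 4-pivalate (both C4 epimers) | CON(C)C(=O)CO[C@]1(CC)CC(OC(=O)C(C)(C)C)c2c(OC)c(OC)cc(OC)c2C1=O | intermediate
13 | (2R)-Weinreb amide ether, C3=C4 alkene | CON(C)C(=O)CO[C@]1(CC)C=Cc2c(OC)c(OC)cc(OC)c2C1=O | intermediate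
14 | (2R,3S,4S)-Weinreb amide ether, 3,4-cis-diol | CON(C)C(=O)CO[C@]1(CC)[C@@H](O)[C@@H](O)c2c(OC)c(OC)cc(OC)c2C1=O | intermediate
15 | (2R,3S,4S)-Weinreb amide ether, 3,4-acetonide | CON(C)C(=O)CO[C@]1(CC)[C@H]2OC(C)(C)O[C@H]2c3c(OC)c(OC)cc(OC)c3C1=O | intermediate
16 | 2,4,5-trimethoxybenzoic acid | COc1cc(OC)c(C(=O)O)cc1OC | starting material
17 | lithium 6-lithio-2,4,5-trimethoxybenzoate | [Li+].[O-]C(=O)c1c([Li])c(OC)c(OC)cc1OC | intermediate
18 | 2-bromo-3,4,6-trimethoxybenzoic acid | OC(=O)c1c(Br)c(OC)c(OC)cc1OC | intermediate
19 | n-propylmagnesium chloride | CCC[Mg]Cl | starting material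
20 | 2-bromo-3,4,6-trimethoxybenzoyl chloride | ClC(=O)c1c(Br)c(OC)c(OC)cc1OC | intermediate
21 | 1-(2-bromo-3,4,6-trimethoxyphenyl)butan-1-one | CCCC(=O)c1c(OC)cc(OC)c(OC)c1Br | intermediate
22 | (Z)-TIPS enol ether of 21 | CC/C=C(\O[Si](C(C)C)(C(C)C)C(C)C)c1c(OC)cc(OC)c(OC)c1Br | intermediate
23 | aryllithium from 22 | CC/C=C(\O[Si](C(C)C)(C(C)C)C(C)C)c1c(OC)cc(OC)c(OC)c1[Li] | intermediate
24 | key-step precursor: C1' TIPS enol ether, C4' ketone, CH2–O link to fragment B acetonide (2R,3S,4S) | CC/C=C(\O[Si](C(C)C)(C(C)C)C(C)C)c1c(OC)cc(OC)c(OC)c1C(=O)CO[C@]2(CC)[C@H]3OC(C)(C)O[C@H]3c4c(OC)c(OC)cc(OC)c4C2=O | intermediate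
25 | lithium C4'–C3' enolate of 24 | CC/C=C(\O[Si](C(C)C)(C(C)C)C(C)C)c1c(OC)cc(OC)c(OC)c1C([O-])=CO[C@]2(CC)[C@H]3OC(C)(C)O[C@H]3c4c(OC)c(OC)cc(OC)c4C2=O.[Li+] | intermediate
26 | 2',3'-dihydro-1',4'-naphthoquinone (C2', C3' unassigned) | CCC1C(O[C@]2(CC)[C@H]3OC(C)(C)O[C@H]3c4c(OC)c(OC)cc(OC)c4C2=O)C(=O)c5c(OC)c(OC)cc(OC)c5C1=O | intermediate
27 | naphthalene-1',4'-diol tautomer | CCc1c(O[C@]2(CC)[C@H]3OC(C)(C)O[C@H]3c4c(OC)c(OC)cc(OC)c4C2=O)c(O)c5c(OC)c(OC)cc(OC)c5c1O | intermediate
28 | key-step product: 2'-ethyl-5',6',8'-trimethoxynaphthoquinon-3'-yl ether of the fragment B acetonide | CCC1=C(O[C@]2(CC)[C@H]3OC(C)(C)O[C@H]3c4c(OC)c(OC)cc(OC)c4C2=O)C(=O)c5c(OC)c(OC)cc(OC)c5C1=O | intermediate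
29 | quinone ether of the (2R,3S,4S)-3,4-diol | CCC1=C(O[C@]2(CC)[C@@H](O)[C@@H](O)c3c(OC)c(OC)cc(OC)c3C2=O)C(=O)c4c(OC)c(OC)cc(OC)c4C1=O | intermediate
30 | (2S)-hexamethyl ether of the target | CCC1=C(O[C@]2(CC)C(=O)C(=O)c3c(OC)c(OC)cc(OC)c3C2=O)C(=O)c4c(OC)c(OC)cc(OC)c4C1=O | intermediate
31 | CNP0325426.1, (2S) | CCC1=C(O[C@]2(CC)C(=O)C(=O)c3c(O)c(O)cc(O)c3C2=O)C(=O)c2c(O)c(O)cc(O)c2C1=O | target

Total step count: 17. Longest linear sequence: 14 (steps 1–9 and 13–17). The fragment A branch (steps 10–12) joins at step 13.

Steps most likely to fail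

Step 14. Three processes may intervene:
- The oxidised C3' centre may dimerise or be chlorinated faster than it reaches C2'.
- The first-formed diketone may lose the fragment B alkoxide by beta-elimination before it aromatises.
- Aromatisation may be slow.

The fallback sets out from 24 and returns at 28. It replaces the one-pot electron-transfer coupling by a polar, two-stage closure of the same bond. Enolate 25 is sulfenylated with PhSSO2Ph to the alpha-phenylsulfanyl ketone F1, which stores the oxidation as a C–S bond. AgOTf with 2,6-di-tert-butyl-4-methylpyridine in CH2Cl2 at −78 °C then ionises the O,S-acetal. The tethered enol silane traps the oxocarbenium ion in a Mukaiyama-type alkylation, the reaction type used to make C-glycosides from thioglycosides. This gives diketone 26 under base-free conditions. Diketone 26 is isolated, tautomerised on silica gel to 27 and oxidised with Ag2O to 28.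

Step 16. The half-oxidised ketol may enolise and expel the quinonyl oxide, or the C3–C4 bond may be cleaved oxidatively. The fallback sets out from 28 and returns at 31. It lowers the leaving-group ability of the ether oxygen before the oxidation.
- Aqueous Na2S2O4 reduces 28 back to diol 27.
- Ac2O and pyridine convert 27 into the naphthalene-1,4-diyl diacetate F2.
- Aqueous CF3CO2H frees the diol F3.
- The activated-DMSO oxidation then gives the diketone F4, in which the oxygen belongs to an ordinary aryl ether.
- BBr3 followed by a methanol quench (the HBr formed strips both acetates) gives the leuco form of the target F5.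
- Air oxidises F5 to 31.

Step 10. Metalation may occur at C3 between the two methoxy groups, or the alkyllithium may add to the carboxylate. The fallback sets out from 16 and returns at 21. It uses the stronger tertiary-amide director.
- Acid 16 is condensed with Et2NH (EDC·HCl) to the diethylamide F6.
- s-BuLi/TMEDA followed by BrCl2CCCl2Br gives the bromo amide F7.
- Cp2Zr(H)Cl reduces the hindered amide to the aldehyde F8.
- Grignard reagent 19 adds to give the carbinol F9.
- Dess–Martin oxidation gives ketone 21.

Further compounds
F1 | step 14 | alpha-phenylsulfanyl ketone from 24 (C3' epimers) | CC/C=C(\O[Si](C(C)C)(C(C)C)C(C)C)c1c(OC)cc(OC)c(OC)c1C(=O)C(Sc5ccccc5)O[C@]2(CC)[C@H]3OC(C)(C)O[C@H]3c4c(OC)c(OC)cc(OC)c4C2=O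
F2 | step 16 | naphthalene-1',4'-diyl diacetate of 27 | CCc1c(O[C@]2(CC)[C@H]3OC(C)(C)O[C@H]3c4c(OC)c(OC)cc(OC)c4C2=O)c(OC(C)=O)c5c(OC)c(OC)cc(OC)c5c1OC(C)=O
F3 | step 16 | diacetate with free (3S,4S)-diol | CCc1c(O[C@]2(CC)[C@@H](O)[C@@H](O)c3c(OC)c(OC)cc(OC)c3C2=O)c(OC(C)=O)c4c(OC)c(OC)cc(OC)c4c1OC(C)=O
F4 | step 16 | diacetate with fragment B as the 1,3,4-trione | CCc1c(O[C@]2(CC)C(=O)C(=O)c3c(OC)c(OC)cc(OC)c3C2=O)c(OC(C)=O)c4c(OC)c(OC)cc(OC)c4c1OC(C)=O
F5 | step 16 | leuco (1',4'-dihydroxy) form of the target | CCc1c(O[C@]2(CC)C(=O)C(=O)c3c(O)c(O)cc(O)c3C2=O)c(O)c4c(O)c(O)cc(O)c4c1O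
F6 | step 10 | N,N-diethyl-2,4,5-trimethoxybenzamide | CCN(CC)C(=O)c1cc(OC)c(OC)cc1OC
F7 | step 10 | 2-bromo-N,N-diethyl-3,4,6-trimethoxybenzamide | CCN(CC)C(=O)c1c(Br)c(OC)c(OC)cc1OC
F8 | step 10 | 2-bromo-3,4,6-trimethoxybenzaldehyde | O=Cc1c(Br)c(OC)c(OC)cc1OC
F9 | step 10 | 1-(2-bromo-3,4,6-trimethoxyphenyl)butan-1-ol (racemic) | CCCC(O)c1c(OC)cc(OC)c(OC)c1Br
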